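**Strategy**

Each quaternary carbon (C3 of a C15 chain) stands para to a phenolic oxygen: O–C4 on the phenol ring, the central O–C2′ on the pyrogallol ring. The route therefore first builds the easier C–O isomer: a diaryl ether whose two oxygens carry an (R)- and an (S)-nerolidyl (tertiary allyl) group, each flanked by two substituted ortho carbons (Br/OAr; OAr/OSi). One thermal double para-Claisen (Claisen–Cope) relay then moves both chains from oxygen to the para carbons, forming both aryl–C(quaternary) bonds and both stereocentres by chirality transfer and freeing both phenols. The C–O stereocentres come from Pd-catalysed asymmetric O-allylation of phenols with farnesyl carbonate.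

Key step: step 8

Abbreviations: (R)-Ner = (3R,6E)-3,7,11-trimethyldodeca-1,6,10-trien-3-yl; (S)-Ner = its (3S,6E) enantiomer; farnesyl = (2E,6E)-3,7,11-trimethyldodeca-2,6,10-trien-1-yl; L = N,N′-(cyclohexane-1,2-diyl)bis[2-(diphenylphosphino)benzamide]; ring A = the monohydroxy ring, ring B = the dihydroxy ring.

Assumption: (R,R)-L is taken to give the (R)-ether 5 and (S,S)-L the (S)-ether 6; if the sense of induction is the opposite, the two ligand antipodes are exchanged between steps 3 and 4.

**Route**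

Step 1
Reactants: 1 (2E,6E)-farnesol
Product: 2 (2E,6E)-farnesyl methyl carbonate
Conditions: MeOCOCl, pyridine, CH2Cl2, 0 °C
Reagents that add atoms: methyl chloroformate, COC(=O)Cl
Why: Acylation of the primary allylic alcohol with a chloroformate (carbonate formation) is routine and turns C1–O into the leaving group needed for π-allyl formation; no stereocentre is formed.

Step 2
Reactants: 3 3-bromocatechol
Product: 4 2-bromo-6-(triisopropylsilyloxy)phenol
Conditions: TIPSCl (1.05 equiv), imidazole, DMF, 0 °C to rt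
Reagents that add atoms: chlorotriisopropylsilane, CC(C)[Si](Cl)(C(C)C)C(C)C
Why: In this monosilylation of a catechol the bulky silyl chloride should take the unhindered OH remote from Br, and any O-to-O silyl transfer leads to the same isomer because it leaves the more acidic, Br-flanked OH free; TIPS is chosen because it migrates slowly in the later phenoxide.

Step 3
Reactants: 4 2-bromo-6-(triisopropylsilyloxy)phenol; 2 (2E,6E)-farnesyl methyl carbonate
Product: 5 1-bromo-2-[(R)-Ner-oxy]-3-(triisopropylsilyloxy)benzene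
Conditions: Pd2(dba)3·CHCl3 (2 mol%), (R,R)-L (6 mol%), CH2Cl2, 0 °C to rt
Reagents that add atoms: none
Why: In this Pd-catalysed asymmetric allylic O-alkylation (Tsuji–Trost type, known for phenols with geranyl-type carbonates) the phenoxide attacks the fully substituted terminus of the π-farnesyl–Pd complex inside the chiral pocket of the ligand, which selects one face of the E-configured terminus and so sets the C3–O stereocentre as R.

Step 4
Reactants: 4 2-bromo-6-(triisopropylsilyloxy)phenol; 2 (2E,6E)-farnesyl methyl carbonate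
Product: 6 1-bromo-2-[(S)-Ner-oxy]-3-(triisopropylsilyloxy)benzene
Conditions: Pd2(dba)3·CHCl3 (2 mol%), (S,S)-L (6 mol%), CH2Cl2, 0 °C to rt
Reagents that add atoms: none
Why: The same Tsuji–Trost-type asymmetric O-allylation with the antipodal ligand presents the mirror-image pocket to the same E-configured allyl terminus and so sets the C3–O stereocentre as S.

Step 5
Reactants: 5 1-bromo-2-[(R)-Ner-oxy]-3-(triisopropylsilyloxy)benzene
Product: 7 3-bromo-2-[(R)-Ner-oxy]phenol
Conditions: TBAF, THF, 0 °C; aq NH4Cl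
Reagents that add atoms: none
Why: Fluoride-mediated desilylation frees the phenol at low temperature under non-acidic conditions, so the acid- and heat-sensitive tertiary allyl aryl ether and its stereocentre are not touched.

Step 6
Reactants: 6 1-bromo-2-[(S)-Ner-oxy]-3-(triisopropylsilyloxy)benzene
Product: 10 {2-[(S)-Ner-oxy]-3-(triisopropylsilyloxy)phenyl}boronic acid, via aryllithium 8 (not isolated), via lithium aryltriisopropoxyborate 9 (not isolated)
Conditions: n-BuLi, THF, −78 °C; B(OiPr)3, −78 to 0 °C; aq NH4Cl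
Reagents that add atoms: triisopropyl borate, CC(C)OB(OC(C)C)OC(C)C; water, O
Why: Br–Li exchange at −78 °C and trapping by the borate (lithiation–borylation) should outrun attack of the aryllithium on the neighbouring allyl ether, and the near-neutral hydrolysis gives the boronic acid with the C–O stereocentre untouched.

Step 7
Reactants: 7 3-bromo-2-[(R)-Ner-oxy]phenol; 10 {2-[(S)-Ner-oxy]-3-(triisopropylsilyloxy)phenyl}boronic acid
Product: 11 1-bromo-2-[(R)-Ner-oxy]-3-{2-[(S)-Ner-oxy]-3-(triisopropylsilyloxy)phenoxy}benzene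
Conditions: Cu(OAc)2 (2 equiv), pyridine, 4 Å MS, CH2Cl2, air, rt
Reagents that add atoms: none
Why: The Chan–Lam coupling (Cu(II)-mediated oxidative C–O coupling of an arylboronic acid with a phenol) runs at rt under weakly basic conditions that both tertiary allyl ethers tolerate, leaves the aryl bromide of 7 alone, and uses each nerolidyl group as the protecting group of its own oxygen.

Step 8
Reactants: 11 1-bromo-2-[(R)-Ner-oxy]-3-{2-[(S)-Ner-oxy]-3-(triisopropylsilyloxy)phenoxy}benzene
Product: 15 2-bromo-6-{2-hydroxy-5-[(S)-Ner]-3-(triisopropylsilyloxy)phenoxy}-4-[(R)-Ner]phenol, via ring-B ortho-dienone 12 (not isolated), via mono-rearranged phenol 13 (not isolated), via ring-A ortho-dienone 14 (not isolated)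
Conditions: PhNEt2 (degassed), 150 °C, Ar
Reagents that add atoms: none
Why: Proposed new method: each aryl nerolidyl ether should undergo an aromatic Claisen [3,3] shift to a substituted ortho carbon, giving a cyclohexa-2,4-dienone (12, 14) that cannot enolise and therefore passes the chain on by a Cope [3,3] shift to the para carbon, after which tautomerisation restores the phenol (13, then 15; the order of the two rings is immaterial). The closest known reaction type is the para-Claisen rearrangement of 2,6-disubstituted aryl allyl ethers, which is stereospecific for α-substituted secondary allyl groups; carrying a tertiary C–O stereocentre into an all-carbon quaternary centre, twice in one molecule, is the extension proposed here. No ring is closed. Each new stereocentre (C3 of each chain) is controlled by the C3–O stereocentre of its ether: the first shift stores the information in the ring sp3 carbon and the new alkene geometry, and two successive chair transition states bring the para carbon to the face of C3 that oxygen left, so the (R)-ether should give the (R)-aryl centre on ring A and the (S)-ether the (S)-centre on ring B, whichever of methyl or chain is equatorial in the first chair. The step needs para- over ortho-selectivity, secured by the substituents on both ortho carbons of each ether oxygen (Br and OAr on ring A, OAr and OSi on ring B), and a concerted shift over ionisation to farnesenes, which the basic aprotic medium should favour.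

Step 9
Reactants: 15 2-bromo-6-{2-hydroxy-5-[(S)-Ner]-3-(triisopropylsilyloxy)phenoxy}-4-[(R)-Ner]phenol
Product: 18 3-{2-hydroxy-5-[(R)-Ner]phenoxy}-5-[(S)-Ner]benzene-1,2-diol (target), via trilithiated species 16 (not isolated), via debrominated silyl ether 17 (not isolated)
Conditions: t-BuLi (5 equiv), THF, −78 °C; MeOH; then TBAF, rt; aq NH4Cl
Reagents that add atoms: none
Why: Halogen–lithium exchange on the lithium phenoxide followed by protonation removes the blocking bromine and fluoride then cleaves the aryl silyl ether, while the isolated alkenes and both quaternary stereocentres are inert to these reagents.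

**Compound list**

1 | (2E,6E)-farnesol | OC/C=C(\C)CC/C=C(\C)CCC=C(C)C | starting material
2 | (2E,6E)-farnesyl methyl carbonate | COC(=O)OC/C=C(\C)CC/C=C(\C)CCC=C(C)C | intermediate
3 | 3-bromocatechol (3-bromobenzene-1,2-diol) | Oc1cccc(Br)c1O | starting material
4 | 2-bromo-6-(triisopropylsilyloxy)phenol | Oc1c(Br)cccc1O[Si](C(C)C)(C(C)C)C(C)C | intermediate
5 | 1-bromo-2-[(R)-Ner-oxy]-3-(triisopropylsilyloxy)benzene | C=C[C@@](C)(CC/C=C(\C)CCC=C(C)C)Oc1c(Br)cccc1O[Si](C(C)C)(C(C)C)C(C)C | intermediate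
6 | 1-bromo-2-[(S)-Ner-oxy]-3-(triisopropylsilyloxy)benzene | C=C[C@](C)(CC/C=C(\C)CCC=C(C)C)Oc1c(Br)cccc1O[Si](C(C)C)(C(C)C)C(C)C | intermediate
7 | 3-bromo-2-[(R)-Ner-oxy]phenol | C=C[C@@](C)(CC/C=C(\C)CCC=C(C)C)Oc1c(Br)cccc1O | intermediate
8 | {2-[(S)-Ner-oxy]-3-(triisopropylsilyloxy)phenyl}lithium | C=C[C@](C)(CC/C=C(\C)CCC=C(C)C)Oc1c([Li])cccc1O[Si](C(C)C)(C(C)C)C(C)C | intermediate
9 | lithium {2-[(S)-Ner-oxy]-3-(triisopropylsilyloxy)phenyl}triisopropoxyborate | C=C[C@](C)(CC/C=C(\C)CCC=C(C)C)Oc1c([B-](OC(C)C)(OC(C)C)OC(C)C)cccc1O[Si](C(C)C)(C(C)C)C(C)C.[Li+] | intermediate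
10 | {2-[(S)-Ner-oxy]-3-(triisopropylsilyloxy)phenyl}boronic acid | C=C[C@](C)(CC/C=C(\C)CCC=C(C)C)Oc1c(B(O)O)cccc1O[Si](C(C)C)(C(C)C)C(C)C | intermediate
11 | 1-bromo-2-[(R)-Ner-oxy]-3-{2-[(S)-Ner-oxy]-3-(triisopropylsilyloxy)phenoxy}benzene | C=C[C@@](C)(CC/C=C(\C)CCC=C(C)C)Oc1c(Br)cccc1Oc1cccc(O[Si](C(C)C)(C(C)C)C(C)C)c1O[C@](C)(C=C)CC/C=C(\C)CCC=C(C)C | intermediate
12 | ring-B ortho-dienone, (6S)-6-{3-bromo-2-[(R)-Ner-oxy]phenoxy}-6-farnesyl-2-(triisopropylsilyloxy)cyclohexa-2,4-dien-1-one (representative: shift to the aryloxy-bearing carbon, 2E alkene) | C=C[C@@](C)(CC/C=C(\C)CCC=C(C)C)Oc1c(Br)cccc1O[C@@]1(C/C=C(\C)CC/C=C(\C)CCC=C(C)C)C=CC=C(O[Si](C(C)C)(C(C)C)C(C)C)C1=O | intermediate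
13 | mono-rearranged phenol, 2-{3-bromo-2-[(R)-Ner-oxy]phenoxy}-4-[(S)-Ner]-6-(triisopropylsilyloxy)phenol | C=C[C@@](C)(CC/C=C(\C)CCC=C(C)C)Oc1c(Br)cccc1Oc1cc([C@](C)(C=C)CC/C=C(\C)CCC=C(C)C)cc(O[Si](C(C)C)(C(C)C)C(C)C)c1O | intermediate
14 | ring-A ortho-dienone, (6R)-2-bromo-6-farnesyl-6-{2-hydroxy-5-[(S)-Ner]-3-(triisopropylsilyloxy)phenoxy}cyclohexa-2,4-dien-1-one (representative: shift to the aryloxy-bearing carbon, 2E alkene) | O=C1C(Br)=CC=C[C@@]1(C/C=C(\C)CC/C=C(\C)CCC=C(C)C)Oc1cc([C@](C)(C=C)CC/C=C(\C)CCC=C(C)C)cc(O[Si](C(C)C)(C(C)C)C(C)C)c1O | intermediate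
15 | 2-bromo-6-{2-hydroxy-5-[(S)-Ner]-3-(triisopropylsilyloxy)phenoxy}-4-[(R)-Ner]phenol | C=C[C@@](C)(CC/C=C(\C)CCC=C(C)C)c1cc(Br)c(O)c(Oc2cc([C@](C)(C=C)CC/C=C(\C)CCC=C(C)C)cc(O[Si](C(C)C)(C(C)C)C(C)C)c2O)c1 | intermediate
16 | trilithiated species from 15 (C3–Li on ring A, both phenols as O–Li) | C=C[C@@](C)(CC/C=C(\C)CCC=C(C)C)c1cc([Li])c(O[Li])c(Oc2cc([C@](C)(C=C)CC/C=C(\C)CCC=C(C)C)cc(O[Si](C(C)C)(C(C)C)C(C)C)c2O[Li])c1 | intermediate
17 | debrominated silyl ether, 2-{2-hydroxy-5-[(S)-Ner]-3-(triisopropylsilyloxy)phenoxy}-4-[(R)-Ner]phenol | C=C[C@@](C)(CC/C=C(\C)CCC=C(C)C)c1ccc(O)c(Oc2cc([C@](C)(C=C)CC/C=C(\C)CCC=C(C)C)cc(O[Si](C(C)C)(C(C)C)C(C)C)c2O)c1 | intermediate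
18 | 3-{2-hydroxy-5-[(R)-Ner]phenoxy}-5-[(S)-Ner]benzene-1,2-diol (CNP0296687.1) | C=C[C@@](C)(CC/C=C(\C)CCC=C(C)C)c1ccc(O)c(Oc2cc([C@](C)(C=C)CC/C=C(\C)CCC=C(C)C)cc(O)c2O)c1 | target

**Step count and risks**

Total step count: 9. Longest linear sequence: 6 steps (steps 2, 4, 6, 7, 8, 9 from 3-bromocatechol; equally steps 1, 4, 6, 7, 8, 9 from farnesol).

1. Step 8 (Proposed new method). What may go wrong: heterolysis or retro-ene cleavage of the tertiary allyl–oxygen bonds with loss of the C15 unit as farnesenes; expulsion of bromine from a ring-A dienone when the first shift goes to the bromine-bearing carbon; or leakage through boat transition states or dissociation–recombination that erodes the transfer of chirality. Fallback with known chemistry, setting out from 1 and coming back at 18 without any rearrangement: 1 is converted with diethyl chlorophosphate and pyridine into (2E,6E)-farnesyl diethyl phosphate F1. Commercial 1-bromo-4-(methoxymethoxy)benzene is lithiated and transmetalated with Et2AlCl to diethyl[4-(methoxymethoxy)phenyl]aluminium F2, which should undergo NHC–Cu-catalysed enantioselective SN2′ allylic substitution with F1 to give 1-(methoxymethoxy)-4-[(R)-Ner]benzene F3. Directed ortho-lithiation next to the MOM ether and borylation then give {2-(methoxymethoxy)-5-[(R)-Ner]phenyl}boronic acid F4. With the antipodal NHC ligand, [3,4-bis(methoxymethoxy)phenyl]diethylaluminium F5 (from commercial 4-bromo-1,2-bis(methoxymethoxy)benzene) and F1 give 1,2-bis(methoxymethoxy)-4-[(S)-Ner]benzene F6. Lithiation of F6 at the only unhindered position ortho to a MOM ether, borylation and oxidation with H2O2 give 2,3-bis(methoxymethoxy)-5-[(S)-Ner]phenol F7. Chan–Lam coupling of F4 with F7 gives the tris-MOM diaryl ether F8, and HCl in MeOH releases 18.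

2. Step 7. What may go wrong: slow transmetalation and C–O bond formation because both partners carry an ortho tertiary alkoxy group, so that protodeboronation and oxidation of 10 outrun the coupling. Fallback, setting out from 5 and 6 and coming back at 18, with the union moved behind the rearrangement so that heat can be used: each ether is rearranged on its own (PhNEt2, 150 °C), 6 giving 2-bromo-4-[(S)-Ner]-6-(triisopropylsilyloxy)phenol F9 and 5 giving 2-bromo-4-[(R)-Ner]-6-(triisopropylsilyloxy)phenol F11. MOMCl and iPr2NEt convert them into 1-bromo-2-(methoxymethoxy)-5-[(S)-Ner]-3-(triisopropylsilyloxy)benzene F10 and its (R)-Ner enantiomer F12. F12 is debrominated and desilylated (t-BuLi; MeOH; then TBAF) to 2-(methoxymethoxy)-5-[(R)-Ner]phenol F13. An Ullmann ether coupling of F13 with the aryl bromide F10 (CuI, N,N-dimethylglycine, Cs2CO3, dioxane, 90 °C) gives the protected diaryl ether F14, and HCl in MeOH followed by TBAF gives 18.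

3. Step 3 (step 4 is the same reaction with the antipodal ligand and shares the concern). What may go wrong: attack of the hindered, fairly acidic phenoxide at the primary allyl terminus, or re-ionisation of the product ether by Pd(0), giving the linear farnesyl ether and eroding the enantiomeric purity, which would show later as diastereomers of 18. Fallback, setting out from 1 and coming back at 5, with the stereocentre taken from a reagent-controlled epoxidation and transferred stereospecifically: Sharpless asymmetric epoxidation of 1 with D-(−)-diethyl tartrate gives (2R,3R)-2,3-epoxyfarnesol F15. I2, PPh3 and imidazole give the epoxy iodide (2S,3R)-2,3-epoxy-1-iodo-3,7,11-trimethyldodeca-6,10-diene F16, which zinc in AcOH/MeOH opens reductively to (3R,6E)-nerolidol F17. n-BuLi and methyl chloroformate give (3R,6E)-nerolidyl methyl carbonate F18. Rh-catalysed enantiospecific allylic etherification of F18 with the lithium phenoxide of 4 (RhCl(PPh3)3, P(OMe)3, THF) should give 5 with net retention; this reaction type is established for ortho,ortho-disubstituted phenoxides with secondary allylic carbonates and for tertiary allylic carbonates with carbon nucleophiles.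

Further compounds
F1 | step 8 | (2E,6E)-farnesyl diethyl phosphate | CCOP(=O)(OCC)OC/C=C(\C)CC/C=C(\C)CCC=C(C)C
F2 | step 8 | diethyl[4-(methoxymethoxy)phenyl]aluminium | CC[Al](CC)c1ccc(OCOC)cc1
F3 | step 8 | 1-(methoxymethoxy)-4-[(R)-Ner]benzene | C=C[C@@](C)(CC/C=C(\C)CCC=C(C)C)c1ccc(OCOC)cc1
F4 | step 8 | {2-(methoxymethoxy)-5-[(R)-Ner]phenyl}boronic acid | C=C[C@@](C)(CC/C=C(\C)CCC=C(C)C)c1ccc(OCOC)c(B(O)O)c1
F5 | step 8 | [3,4-bis(methoxymethoxy)phenyl]diethylaluminium | CC[Al](CC)c1ccc(OCOC)c(OCOC)c1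
F6 | step 8 | 1,2-bis(methoxymethoxy)-4-[(S)-Ner]benzene | C=C[C@](C)(CC/C=C(\C)CCC=C(C)C)c1ccc(OCOC)c(OCOC)c1
F7 | step 8 | 2,3-bis(methoxymethoxy)-5-[(S)-Ner]phenol | C=C[C@](C)(CC/C=C(\C)CCC=C(C)C)c1cc(O)c(OCOC)c(OCOC)c1
F8 | step 8 | tris-MOM ether of 18, 1,2-bis(methoxymethoxy)-3-{2-(methoxymethoxy)-5-[(R)-Ner]phenoxy}-5-[(S)-Ner]benzene | C=C[C@@](C)(CC/C=C(\C)CCC=C(C)C)c1ccc(OCOC)c(Oc2cc([C@](C)(C=C)CC/C=C(\C)CCC=C(C)C)cc(OCOC)c2OCOC)c1
F9 | step 7 | 2-bromo-4-[(S)-Ner]-6-(triisopropylsilyloxy)phenol | C=C[C@](C)(CC/C=C(\C)CCC=C(C)C)c1cc(Br)c(O)c(O[Si](C(C)C)(C(C)C)C(C)C)c1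
F10 | step 7 | 1-bromo-2-(methoxymethoxy)-5-[(S)-Ner]-3-(triisopropylsilyloxy)benzene | C=C[C@](C)(CC/C=C(\C)CCC=C(C)C)c1cc(Br)c(OCOC)c(O[Si](C(C)C)(C(C)C)C(C)C)c1
F11 | step 7 | 2-bromo-4-[(R)-Ner]-6-(triisopropylsilyloxy)phenol | C=C[C@@](C)(CC/C=C(\C)CCC=C(C)C)c1cc(Br)c(O)c(O[Si](C(C)C)(C(C)C)C(C)C)c1
F12 | step 7 | 1-bromo-2-(methoxymethoxy)-5-[(R)-Ner]-3-(triisopropylsilyloxy)benzene | C=C[C@@](C)(CC/C=C(\C)CCC=C(C)C)c1cc(Br)c(OCOC)c(O[Si](C(C)C)(C(C)C)C(C)C)c1
F13 | step 7 | 2-(methoxymethoxy)-5-[(R)-Ner]phenol | C=C[C@@](C)(CC/C=C(\C)CCC=C(C)C)c1ccc(OCOC)c(O)c1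
F14 | step 7 | 2-(methoxymethoxy)-1-{2-(methoxymethoxy)-5-[(R)-Ner]phenoxy}-5-[(S)-Ner]-3-(triisopropylsilyloxy)benzene | C=C[C@@](C)(CC/C=C(\C)CCC=C(C)C)c1ccc(OCOC)c(Oc2cc([C@](C)(C=C)CC/C=C(\C)CCC=C(C)C)cc(O[Si](C(C)C)(C(C)C)C(C)C)c2OCOC)c1
F15 | step 3 | (2R,3R)-2,3-epoxyfarnesol | OC[C@H]1O[C@]1(C)CC/C=C(\C)CCC=C(C)C
F16 | step 3 | (2S,3R)-2,3-epoxy-1-iodo-3,7,11-trimethyldodeca-6,10-diene (6E) | IC[C@H]1O[C@]1(C)CC/C=C(\C)CCC=C(C)C
F17 | step 3 | (3R,6E)-nerolidol | C=C[C@@](C)(CC/C=C(\C)CCC=C(C)C)O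
F18 | step 3 | (3R,6E)-nerolidyl methyl carbonate | C=C[C@@](C)(CC/C=C(\C)CCC=C(C)C)OC(=O)OC
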